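The birch run has its highest reading of target at 4.00 h, 16.3 % of the starting material charged. The larch run, with 1.6 M of second substrate against 0.40 M, reads 13.7 % at the same time. That gap of 2.6 percentage points stands against a scatter of 1 point per reading.

in all of them: starting material 0.80 M; catalyst 37 mM
- birch: coupling partner 2 M; second substrate 0.40 M; run made earlier
- larch: coupling partner 2 M; second substrate 1.6 M; run made earlier
- flask: coupling partner 2.00 M; second substrate 0.800 M; time 50 h

| birch: time / h | birch: target / % | larch: time / h | larch: target / % |
|---|---|---|---|
| 1.33 | 10.2 | 1.33 | 10.0 |
| 4.00 | 16.3 | 4.00 | 13.7 |
| 12.0 | 10.5 | 12.0 | 9.4 |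
| 40.0 | 2.4 | 40.0 | 1.2 |

(each reading ± 1 percentage point)

- the best time, 50 h at the latest, for target
- the amount of target, in percent of the starting material charged, at that time

One number folds the charges together: the catalyst charge times the coupling partner charge of the flask, over the same product in the birch run, 1.00. It is read here, as an assumption of this reckoning, as the flask's starting power to make target against the earlier runs, at equal starting material. At this value the flask matches those runs in everything but second substrate, of which it holds twice the birch charge and half the larch charge. The geometric mean of the two peak readings is 14.9 % of the charge, so this reckoning gives the flask 14.9 % near 4.00 h. That number has the same value for the birch and larch runs, whose readings at 4.00 h differ by the gap above, so one number is not enough: the second substrate comes in through the mean, and the time in this reckoning is no finer than the spacing of the readings.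

The forecast gives 15 % at 4.2 h, placing the flask at “the geometric midpoint of the two runs”.

The flask gives 14.9 % at 4.66 h, and at 9.32 h it still counts 12.2 %.

    target → over-reaction product (k = 7.20 × 10⁻⁵ s⁻¹)
    catalyst + target ⇌ idle complex (K = 1.40 L mol⁻¹, k = 1.20 × 10⁻⁴ L mol⁻¹ s⁻¹)
    starting material + coupling partner + catalyst → catalyst + target (k = 3.60 × 10⁻⁴ L² mol⁻² s⁻¹)
    starting material + target → side product (k = 2.90 × 10⁻⁵ L mol⁻¹ s⁻¹)
    second substrate + coupling partner + catalyst → catalyst + second product (k = 2.00 × 10⁻⁴ L² mol⁻² s⁻¹)

In these equations the step that makes target is first order in coupling partner and in catalyst, so at equal starting material 1.00 is the ratio of that step's starting rate in the flask to its starting rate in the birch run. For the neighbour flask charged with 0.022 M of catalyst, the number falls to 0.595 and the reckoned peak to 8.87 %; the simulation of that neighbour gives 10.4 %.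

The data were computed for substances that don't exist.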